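The data come from a simulation with constants of no real substance; scatter was added.

Substrate is left over in both earlier runs, and its readings stop falling within their scatter: winter reads 77.5 % at 80.0 min and 78.3 % at 120 min, autumn 52.4 % and 52.1 % at those times. Autumn was charged with more partner than substrate, so we read the leftover this way: partner went elsewhere, and the making of mono adduct has nearly stopped by these later readings.

| setting | winter | autumn | zeta | gamma | delta |
|---|---|---|---|---|---|
| substrate | 10 mM | 10 mM | 10 mM | 10 mM | 10 mM |
| partner | 0.36 equiv | 1.5 equiv | 0.500 equiv | 1.00 equiv | 2.00 equiv |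
| capture agent | 1 mM | 1 mM | 1.00 mM | 1.00 mM | 1.00 mM |
| remark | run made earlier | run made earlier |  |  |  |
| time |  |  | 2.0 h | 2.0 h | 2.0 h |

| run | time / min | mono adduct / % | bis adduct / % | substrate / % |
|---|---|---|---|---|
| winter | 25.0 | 14.3 | 0.6 | 82.7 |
| winter | 50.0 | 13.3 | 0.8 | 80.6 |
| winter | 80.0 | 11.5 | 0 | 77.5 |
| winter | 90.0 | 10.7 | 0.6 | 78.2 |
| winter | 120 | 5.7 | 0.3 | 78.3 |
| autumn | 25.0 | 28.8 | 0 | 64.2 |
| autumn | 50.0 | 24.4 | 1.6 | 59.4 |
| autumn | 80.0 | 19.9 | 0 | 52.4 |
| autumn | 90.0 | 20.6 | 0.2 | 51.7 |
| autumn | 120 | 13.8 | 1.1 | 52.1 |

(scatter of a reading: 1 percentage point)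

1. amount of mono adduct at the end, in percent of the substrate charged, for each flask in turn (zeta, gamma, delta)



What became of the substrate that did react? By 120 min winter has spent 21.7 % of its substrate and autumn 47.9 %, but mono adduct reads 5.7 % and 13.8 %, which is 26.3 % and 28.8 % of the spent amount. Pooled, the runs give 28.0 % for the surviving share s, the mono adduct standing at the end per substrate spent. The partner charges differ 4.17-fold while the two shares read close together, which fits a loss in proportion to the mono adduct present. The new flasks stop at 2.0 h, the time of those last readings, so we carry s over.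

How much substrate will they spend? From winter to autumn, spent substrate grows more slowly than the charge, as the charge raised to a power n that these two runs read as 0.555. Multiplying by s, our own reckoning gives 7.30 %, 10.7 % and 15.7 %, the last reaching beyond autumn's charge.

The forecast, working from mono adduct directly, says “This dependence is sublinear” and gives 8.6 %, 12.6 % and 17.2 %, above ours at each point.

    substrate + partner → mono adduct (k = 0.0610 /M/s)
    partner + mono adduct → bis adduct (k = 0.00200 /M/s)
    2 partner → self-condensation product (k = 0.0950 /M/s)
    mono adduct → decomposed reagent (k = 2.10 × 10⁻⁴ /s)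
    mono adduct + capture agent → trapped intermediate (k = 0.00480 /M/s)

Zeta, gamma and delta end with 8.41 %, 11.7 % and 14.6 % of mono adduct, so the forecast stands within its margin. In zeta, partner, the limiting reagent, is down to 1.2 % of its charge at 2.00 h, with substrate at 71.8 %. Applied to that substrate, s gives 7.90 % of mono adduct for zeta, against 8.41 %. Delta ends with substrate at 47.6 %, and there s gives 14.7 %, against 14.6 %.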